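**Retrosynthetic overview**
1. The esters go on last. The C7 isovalerate comes from acylation. The C9 tiglate and the C7 carbinol are set together by an Evans–Tishchenko reaction of 9-hydroxy-7-ketone 16 with tiglaldehyde.
2. Ring C (seven-membered, C4–C5–C6–C7–C8–C9–C10) is not closed as such. Ketone 16 arises from the six-membered ring C4–C5–C7–C8–C9–C10 of isopropenyl carbinol 15 by a semipinacol ring expansion in which C5 moves from C7 to C6.
3. Enabling feature: C7 (oxygen-bearing), C6 (gem-dimethyl) and C5 (cyclobutane methine) form the retron of an α,α-dimethyl ketone. With C6 taken out of the ring, the C7 carbonyl sits directly on C5 and first serves to close ring B.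
4. Tricycle 11 comes from cis-decalin bromo enone 9 (C5–C11, enolate alkylation). Enone 9 comes from Diels–Alder adduct 8 (C8=C9, aldol condensation), and 8 from diene 7 and bromoenal 3. The C1 and C9 oxygens enter by allylic oxidation and conjugate borylation.
5. Order of rings: A (Diels–Alder), the six-membered forerunner of C (aldol), B (alkylation), C (ring expansion).

Key step: step 10

Remark on numbering: longipinane numbering is used for all compounds. C1 is the ketone, C2=C3 the alkene with the C3 methyl. C4, C5, C11 and C10 form cyclobutane ring B. C6 is the gem-dimethyl carbon, C7 the isovalerate carbon, C8 the methylene, C9 the tiglate carbon and C10 the methyl-bearing quaternary carbon. Ring A is C1–C2–C3–C4–C10–C11.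
Assumption: the sense of induction of the chiral catalysts in steps 4 and 8 is taken from the accepted models for these catalyst classes. Both antipodes of each catalyst are available.

**Step 1**
Reactants: 1 methacrolein
Product: 3 (E)-3-bromo-2-methylprop-2-enal, via 2,3-dibromo-2-methylpropanal 2 (not isolated)
Conditions: Br2, CH2Cl2, −78 → 0 °C; then Et3N, 0 °C → rt
Reagents that add atoms: bromine BrBr
Why: Bromine addition to the alkene followed by E2 loss of HBr from the tertiary bromide (addition–elimination) should give the more stable E vinyl bromide, with Br trans to CHO.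

**Step 2**
Reactants: 4 tiglaldehyde ((E)-2-methylbut-2-enal)
Product: 5 (3E,5E)-5-methylhepta-3,5-dien-2-one
Conditions: Ph3P=CHC(O)CH3, toluene, 90 °C
Reagents that add atoms: 1-(triphenylphosphoranylidene)propan-2-one CC(=O)C=P(c1ccccc1)(c1ccccc1)c1ccccc1
Why: A Wittig olefination with a stabilised ylide is E-selective and leaves the E trisubstituted alkene of 4 untouched.

**Step 3**
Reactants: 5 (3E,5E)-5-methylhepta-3,5-dien-2-one
Product: 7 (4E)-5-methylhepta-4,6-dien-2-one, via potassium trienolate 6 (not isolated)
Conditions: KOtBu (1.5 equiv), THF/DMSO, 0 °C; poured into ice-cold aq AcOH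
Reagents that add atoms: none
Why: In this deconjugative protonation, equilibrating base removes an ε-proton from the s-trans dienone, which fixes the new C3=C4 alkene as E, and the extended enolate is then protonated kinetically at its α-carbon (C5).

**Step 4**
Reactants: 3 (E)-3-bromo-2-methylprop-2-enal; 7 (4E)-5-methylhepta-4,6-dien-2-one
Product: 8 (1S,2R,6R)-6-bromo-1,3-dimethyl-2-(2-oxopropyl)cyclohex-3-ene-1-carbaldehyde
Conditions: (S)-3,3-diphenyl-1-(2-methylphenyl)tetrahydro-1H,3H-pyrrolo[1,2-c][1,3,2]oxazaborole protonated by HN(SO2CF3)2 (20 mol %), CH2Cl2, −78 → −40 °C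
Reagents that add atoms: none
Why: In this enantioselective Diels–Alder reaction the free diene terminus C1 bonds first to the β-carbon C11 in an asynchronous "ortho" transition state, the endo mode puts CHO cis to the C4 side chain, the E geometry of 3 puts Br trans to both, and the cationic boron catalyst shields one face of the bound enal, so that C4, C10 and C11 are set in absolute terms.

**Step 5**
Reactants: 8 Diels–Alder adduct
Product: 9 (4aR,5R,8aR)-5-bromo-4a,8-dimethyl-4a,5,6,8a-tetrahydronaphthalen-2(1H)-one
Conditions: pyrrolidine (20 mol %), AcOH (20 mol %), 4 Å MS, toluene, 40 °C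
Reagents that add atoms: none
Why: In this amine-catalysed intramolecular aldol condensation only the methyl carbon C8 can reach the non-enolisable aldehyde C9 through a six-membered transition state, the cis arms give the cis-fused enone, and no stereocentre is touched.

**Step 6**
Reactants: 9 cis-decalin bromo enone
Product: 11 (1S,2R,6R,7R)-1,3-dimethyltricyclo[4.4.0.0^2,7]deca-3,9-dien-8-one, via potassium dienolate 10 (not isolated)
Conditions: KHMDS (1.1 equiv), THF, −78 → 0 °C
Reagents that add atoms: none
Why: This is an intramolecular enolate alkylation (4-exo-tet) with close precedent in cis-decalone sulfonates, in which C5 is the only enolisable position and lies on the face of ring A opposite to bromine, so that SN2 displacement with inversion at C11 closes ring B and the new bridge fixes C5.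

**Step 7**
Reactants: 11 tricyclic dienone
Product: 12 (1R,2R,6R,7S)-1,3-dimethyltricyclo[4.4.0.0^2,7]deca-3,9-diene-5,8-dione
Conditions: Rh2(cap)4 (cap = caprolactamate, 1 mol %), t-BuOOH (5 equiv), K2CO3, CH2Cl2, rt
Reagents that add atoms: tert-butyl hydroperoxide CC(C)(C)OO
Why: This allylic C–H oxidation should follow the selectivity of the α-pinene to verbenone conversion, because C1 is the only allylic methylene (C4 is a bridgehead methine and the other enone has no γ-hydrogen).

**Step 8**
Reactants: 12 tricyclic bis-enone
Product: 14 (1R,2R,6R,7S,10R)-10-hydroxy-1,3-dimethyltricyclo[4.4.0.0^2,7]dec-3-ene-5,8-dione, via C9 pinacol boronate 13 (not isolated)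
Conditions: CuCl (5 mol %), NaOtBu (10 mol %), (R,S)-Josiphos (5.5 mol %), B2pin2 (1.1 equiv), MeOH (2 equiv), THF, −20 °C; then NaBO3·4H2O, THF/H2O, rt
Reagents that add atoms: bis(pinacolato)diboron CC1(C)OB(OC1(C)C)B1OC(C)(C)C(C)(C)O1 (boron group of 13); sodium perborate [Na+].[O-]OB=O (oxygen of 14)
Why: In this copper-catalysed enantioselective conjugate borylation with stereoretentive C–B oxidation the boryl copper species adds only to the β-monosubstituted enone at C9 and not to the β,β-disubstituted ring A enone, and because the two faces of C9 differ only in remote groups the ligand decides the 9R configuration.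

**Step 9**
Reactants: 14 β-hydroxy ketone
Product: 15 (1R,2R,6R,7S,8S,10R)-8,10-dihydroxy-1,3-dimethyl-8-(prop-1-en-2-yl)tricyclo[4.4.0.0^2,7]dec-3-en-5-one
Conditions: CH2=C(CH3)MgBr (2.5 equiv), LaCl3·2LiCl (1.0 equiv), THF, −78 °C; aq NH4Cl
Reagents that add atoms: isopropenylmagnesium bromide CC(=C)[Mg]Br
Why: In this Lewis-acid-promoted Grignard 1,2-addition the saturated C7 ketone is more electrophilic than the conjugated, hindered C1 enone, attack anti to the C9 alkoxide should place the isopropenyl group trans to O9, and this C7 centre is erased in step 10.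

**Step 10**
Reactants: 15 isopropenyl carbinol
Product: 16 (4R,5S,9R,10R,11R)-9-hydroxylongipin-2-ene-1,7-dione (3-hydroxy-2,6,6,9-tetramethyltricyclo[5.4.0.0^2,8]undec-9-ene-5,11-dione)
Conditions: [N,N'-bis(3,5-di-tert-butylsalicylidene)-1,2-cyclohexanediaminato]cobalt (5 mol %), N-fluoro-2,4,6-trimethylpyridinium triflate (1.5 equiv), PhSiH3 (1.5 equiv), acetone, 0 °C → rt
Reagents that add atoms: none
Why: Hydrogen-atom transfer from the cobalt hydride (formed from the cobalt salen complex, the oxidant and PhSiH3) to the CH2 terminus of the isopropenyl group gives the tertiary C6 radical, which is captured by divalent cobalt and oxidised to a cationic alkylcobalt species (radical–polar crossover); as cobalt departs, C5 shifts from the carbinol carbon C7 to C6 and loss of the hydroxyl proton leaves the C7 ketone. The closest known reaction type is the cobalt-catalysed radical–polar crossover semipinacol rearrangement of tertiary allylic alcohols, which includes the enlargement of 1-isopropenylcycloalkanols to 2,2-dimethylcycloalkanones. No ring is closed from an open chain: the six-membered ring C4–C5–C7–C8–C9–C10 takes up C6 between C5 and C7 and becomes ring C, so that one operation delivers the most hindered bond of the target (C5–C6), the gem-dimethyl quaternary carbon, the bicyclo[4.1.1]octane core and a C7 carbonyl in 1,3-relation to O9. No new stereocentre is formed, since C5 migrates with retention, the C7 carbinol centre is erased, and C4, C9, C10 and C11 are not touched. Three selectivities are needed: hydrogen-atom transfer to the electron-neutral 1,1-disubstituted alkene and not to the trisubstituted, electron-poor ring A enone (sterics and polarity), cationic character only at C6, which is not attached to the cyclobutane, so that no cyclobutylcarbinyl cation arises and the C7 hydroxyl does not ionise (Markovnikov transfer under non-acidic conditions), and migration of C5 rather than C8 (C5 is more substituted and C8 is deactivated by the C9 oxygen). The C9 hydroxyl lies trans to the isopropenyl group and cannot trap the cation as a cyclic ether.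

**Step 11**
Reactants: 16 9-hydroxy-1,7-dione; 4 tiglaldehyde
Product: 18 (4R,5S,7R,9R,10R,11R)-7-hydroxy-1-oxolongipin-2-en-9-yl (E)-2-methylbut-2-enoate, via tiglaldehyde hemiacetal 17 (not isolated)
Conditions: SmI2 (30 mol %), 4 (6 equiv), THF, −10 °C
Reagents that add atoms: none
Why: In this Evans–Tishchenko reaction the samarium-bound hemiacetal on O9 delivers its hydride to the C7 ketone from the face that carries O9, which gives the anti (7R) carbinol, turns the aldehyde into the C9 tiglate, differentiates the two oxygens and leaves the untethered C1 enone alone.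

**Step 12**
Reactants: 18 mono-tiglate
Product: 19 target, (4R,5S,7R,9R,10R,11R)-7-(3-methylbutanoyloxy)-1-oxolongipin-2-en-9-yl (E)-2-methylbut-2-enoate
Conditions: isovaleryl chloride (3 equiv), DMAP, pyridine, CH2Cl2, 40 °C
Reagents that add atoms: 3-methylbutanoyl chloride CC(C)CC(=O)Cl
Why: DMAP-catalysed acylation of the only free hydroxyl proceeds with retention at C7 and does not disturb the tiglate or the enone.

**Compound list**
1 | methacrolein | CC(=C)C=O | starting material
2 | 2,3-dibromo-2-methylpropanal | BrCC(C)(Br)C=O | intermediate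
3 | (E)-3-bromo-2-methylprop-2-enal | Br/C=C(\C)C=O | intermediate
4 | tiglaldehyde | C/C=C(\C)C=O | starting material
5 | (3E,5E)-5-methylhepta-3,5-dien-2-one | CC(=O)/C=C/C(C)=C/C | intermediate
6 | potassium (4E)-5-methylhepta-2,4,6-trien-2-olate | [K+].CC([O-])=C/C=C(C)/C=C | intermediate
7 | (4E)-5-methylhepta-4,6-dien-2-one | CC(=O)C/C=C(C)/C=C | intermediate
8 | (1S,2R,6R)-6-bromo-1,3-dimethyl-2-(2-oxopropyl)cyclohex-3-ene-1-carbaldehyde | CC(=O)C[C@@H]1C(C)=CC[C@@H](Br)[C@]1(C)C=O | intermediate
9 | (4aR,5R,8aR)-5-bromo-4a,8-dimethyl-4a,5,6,8a-tetrahydronaphthalen-2(1H)-one | C1=CC(=O)C[C@@H]2C(C)=CC[C@@H](Br)[C@]12C | intermediate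
10 | potassium dienolate of 9 (deprotonated at C5) | [K+].[O-]C1=C[C@@H]2C(C)=CC[C@@H](Br)[C@]2(C)C=C1 | intermediate
11 | (1S,2R,6R,7R)-1,3-dimethyltricyclo[4.4.0.0^2,7]deca-3,9-dien-8-one | C1=CC(=O)[C@@H]2[C@H]3CC=C(C)[C@@H]2[C@]31C | intermediate
12 | (1R,2R,6R,7S)-1,3-dimethyltricyclo[4.4.0.0^2,7]deca-3,9-diene-5,8-dione | C1=CC(=O)[C@@H]2[C@H]3C(=O)C=C(C)[C@@H]2[C@]31C | intermediate
13 | (1R,2R,6R,7S,10R)-1,3-dimethyl-10-(4,4,5,5-tetramethyl-1,3,2-dioxaborolan-2-yl)tricyclo[4.4.0.0^2,7]dec-3-ene-5,8-dione | CC1(C)OB(OC1(C)C)[C@@H]2CC(=O)[C@@H]3[C@H]4C(=O)C=C(C)[C@@H]3[C@]42C | intermediate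
14 | (1R,2R,6R,7S,10R)-10-hydroxy-1,3-dimethyltricyclo[4.4.0.0^2,7]dec-3-ene-5,8-dione | O[C@@H]1CC(=O)[C@@H]2[C@H]3C(=O)C=C(C)[C@@H]2[C@]31C | intermediate
15 | (1R,2R,6R,7S,8S,10R)-8,10-dihydroxy-1,3-dimethyl-8-(prop-1-en-2-yl)tricyclo[4.4.0.0^2,7]dec-3-en-5-one | O[C@@H]1C[C@@](O)(C(C)=C)[C@@H]2[C@H]3C(=O)C=C(C)[C@@H]2[C@]31C | intermediate
16 | (4R,5S,9R,10R,11R)-9-hydroxylongipin-2-ene-1,7-dione | O[C@@H]1CC(=O)C(C)(C)[C@@H]2[C@H]3C(=O)C=C(C)[C@@H]2[C@]31C | intermediate
17 | hemiacetal of 16 (O9) and tiglaldehyde | C/C=C(\C)C(O)O[C@@H]1CC(=O)C(C)(C)[C@@H]2[C@H]3C(=O)C=C(C)[C@@H]2[C@]31C | intermediate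
18 | (4R,5S,7R,9R,10R,11R)-7-hydroxy-1-oxolongipin-2-en-9-yl (E)-2-methylbut-2-enoate | C/C=C(\C)C(=O)O[C@@H]1C[C@@H](O)C(C)(C)[C@@H]2[C@H]3C(=O)C=C(C)[C@@H]2[C@]31C | intermediate
19 | (4R,5S,7R,9R,10R,11R)-7-(3-methylbutanoyloxy)-1-oxolongipin-2-en-9-yl (E)-2-methylbut-2-enoate | C/C=C(\C)C(=O)O[C@@H]1C[C@@H](OC(=O)CC(C)C)C(C)(C)[C@@H]2[C@H]3C(=O)C=C(C)[C@@H]2[C@]31C | target

Total step count: 12. Longest linear sequence: 11 (steps 2 to 12).

**Steps most likely to fail**

Step 4. The ketone of 7 may compete for the boron catalyst, and 7 may reconjugate under acid. Either process would lead to low conversion or poor facial selectivity. The fallback sets out from 3 and 7 and gives up catalytic induction. The cycloaddition is run with EtAlCl2 in CH2Cl2 at −78 °C and should give 8 together with the mirror-image adduct F1. The aldehydes are condensed with (1R,2R)-N,N'-dimethyl-1,2-diphenylethane-1,2-diamine to give the diastereomeric aminal F2 (from 8) and aminal F3 (from F1). These are separated by chromatography. Mild hydrolysis of F2 (aq AcOH, THF) comes back to the route at 8.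

Step 10. The cationic intermediate may collapse to the epoxide, or the alkene may simply be hydrogenated, instead of undergoing the 1,2-shift. The fallback sets out from 14 and uses a selenium-based semipinacol ring enlargement. Addition of 2-lithio-2-(methylselanyl)propane (from 2,2-bis(methylselanyl)propane and n-BuLi, THF, −78 °C) to the C7 ketone should give β-hydroxy selenide F6. Selenophilic activation with AgBF4 on alumina in CH2Cl2 ionises only the C6–Se bond and triggers migration of the more substituted carbon C5. This comes back to the route at 16.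

Step 6. E2 loss of HBr toward C1, or O-alkylation of the dienolate, may outrun C-alkylation. The fallback sets out from 9 and changes the nucleophile to a saturated ketone enolate under equilibrating conditions. Conjugate reduction with [(PPh3)CuH]6 in toluene should give saturated bromo ketone F4. Sodium methylsulfinylmethanide in DMSO equilibrates both enolates, of which only the C5 enolate can cyclise, and gives saturated tricyclic ketone F5. Dehydrogenation with IBX (DMSO, 70 °C), possible only toward C8=C9, comes back to the route at 11.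

**Further compounds**
F1 | step 4 | (1R,2S,6S)-6-bromo-1,3-dimethyl-2-(2-oxopropyl)cyclohex-3-ene-1-carbaldehyde (mirror-image adduct) | CC(=O)C[C@H]1C(C)=CC[C@H](Br)[C@@]1(C)C=O
F2 | step 4 | aminal of 8 with (1R,2R)-N,N'-dimethyl-1,2-diphenylethane-1,2-diamine | CC(=O)C[C@@H]1C(C)=CC[C@@H](Br)[C@]1(C)C2N(C)[C@H](c3ccccc3)[C@@H](c3ccccc3)N2C
F3 | step 4 | aminal of F1 with (1R,2R)-N,N'-dimethyl-1,2-diphenylethane-1,2-diamine | CC(=O)C[C@H]1C(C)=CC[C@H](Br)[C@@]1(C)C2N(C)[C@H](c3ccccc3)[C@@H](c3ccccc3)N2C
F4 | step 6 | saturated bromo ketone (3,4-dihydro derivative of 9) | C1CC(=O)C[C@@H]2C(C)=CC[C@@H](Br)[C@]12C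
F5 | step 6 | saturated tricyclic ketone (9,10-dihydro derivative of 11) | C1CC(=O)[C@@H]2[C@H]3CC=C(C)[C@@H]2[C@]31C
F6 | step 10 | β-hydroxy selenide (C7 carbinol bearing a 2-(methylselanyl)propan-2-yl group) | O[C@@H]1C[C@@](O)(C(C)(C)[Se]C)[C@@H]2[C@H]3C(=O)C=C(C)[C@@H]2[C@]31C
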